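**Plan**

Rings: A = benzo ring of the chroman (C4a to C8a), B = 4-hydroxyphenyl on C2, C = dihydropyran (O1, C2, C3, C4), D = dodecanoylphloroglucinol ring on C4.
Retrosynthesis: first the five O-benzyl groups; then C3–C4 and O1–C2 of ring C together, as a [4+2] cycloreversion to an ortho-quinone methide of ring A and 4-(benzyloxy)styrene; then the C4–C4a bond (aryllithium plus aldehyde); last the formyl and dodecanoyl C–C bonds on ring D.
Enabling feature: O1 and C4 are ortho neighbours on ring A, and C4 is doubly benzylic between ring A (C7 oxygen para to C4a) and the tri-oxygenated ring D, so O1=C8a–C4a=C4 is reachable as a stabilised heterodiene by loss of water from a carbinol; C2 carries the para-oxygenated ring B, so C2=C3 is an electron-rich styrene.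
Forward: ring D is acylated and formylated, ring A is joined at the future C4, ring C closes in the cycloaddition that also brings in ring B, and hydrogenolysis frees the phenols.
Stereochemistry: both centres (2R,4R; 2,4-cis) arise in step 4, cis from endo approach of the styrene to the (E)-methide and the absolute sense from a chiral N-triflylphosphoramide anion; the racemic carbinol centre is erased, so the step is enantioconvergent.
Helpers: the C4 hydroxyl (leaving group, lost as water in step 4) and the benzyl ethers on ring D, which block a competing quinone methide through a ring D oxygen and are removed in step 5.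

Key step: step 4

Remark: 1,3,5-tris(benzyloxy)benzene, 5-(benzyloxy)-2-bromophenol and 4-(benzyloxy)styrene are taken as purchasable benzyl ethers, and the catalyst configuration written in step 4 is provisional (the antipode is used if the correlation described there demands it).

**Step 1**
Reactants: 1 1,3,5-tris(benzyloxy)benzene; 2 dodecanoic acid
Product: 4 1-[2,4,6-tris(benzyloxy)phenyl]dodecan-1-one, via dodecanoic trifluoroacetic anhydride 3 (not isolated)
Conditions: (CF3CO)2O, CH2Cl2, 0 °C to rt
Reagents that add atoms: trifluoroacetic anhydride, O=C(OC(=O)C(F)(F)F)C(F)(F)F (its atoms reach only intermediate 3, not 4)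
Why: Friedel–Crafts acylation by the mixed anhydride 3, which the tri-alkoxy ring of 1 attacks without any metal Lewis acid so that the benzyl ethers are spared, while the new carbonyl group slows a second acylation.

**Step 2**
Reactants: 4 1-[2,4,6-tris(benzyloxy)phenyl]dodecan-1-one
Product: 6 2,4,6-tris(benzyloxy)-3-dodecanoylbenzaldehyde, via aryl iminium dichlorophosphate 5 (not isolated)
Conditions: POCl3, DMF, 0 °C to rt; then H2O
Reagents that add atoms: N,N-dimethylformamide, CN(C)C=O (formyl carbon); water, O (formyl oxygen); phosphoryl chloride, O=P(Cl)(Cl)Cl (counter-ion of intermediate 5 only)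
Why: Vilsmeier–Haack formylation at one of the two equivalent free positions of 4, each still activated by three benzyloxy groups, the ketone being twisted out of conjugation by its two ortho substituents and expected to be too slow to react with the chloroiminium reagent at room temperature.

**Step 3**
Reactants: 7 5-(benzyloxy)-2-bromophenol; 6 2,4,6-tris(benzyloxy)-3-dodecanoylbenzaldehyde
Product: 9 rac-1-[2,4,6-tris(benzyloxy)-3-{[4-(benzyloxy)-2-hydroxyphenyl](hydroxy)methyl}phenyl]dodecan-1-one, via lithium 5-(benzyloxy)-2-lithiophenoxide 8 (not isolated)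
Conditions: 7, n-BuLi (2.1 equiv), THF, −78 to −20 °C; then 6, −78 °C; aq NH4Cl
Reagents that add atoms: n-butyllithium, [Li]CCCC (lithium atoms of intermediate 8 only)
Why: Deprotonation of the phenol and bromine–lithium exchange give the O,C-dilithio species 8, whose carbanion should undergo 1,2-addition to the aldehyde of 6 at −78 °C far faster than it attacks or enolises the ketone shielded by two ortho benzyloxy groups; the carbinol centre forms as a racemate, which is of no consequence because step 4 erases it.

**Step 4**
Reactants: 9 rac-1-[2,4,6-tris(benzyloxy)-3-{[4-(benzyloxy)-2-hydroxyphenyl](hydroxy)methyl}phenyl]dodecan-1-one; 10 4-(benzyloxy)styrene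
Product: 12 1-{2,4,6-tris(benzyloxy)-3-[(2R,4R)-7-(benzyloxy)-2-[4-(benzyloxy)phenyl]-3,4-dihydro-2H-chromen-4-yl]phenyl}dodecan-1-one, via ortho-quinone methide 11 (not isolated)
Conditions: 10 (3 equiv), (R)-3,3'-bis(2,4,6-triisopropylphenyl)-1,1'-binaphthyl-2,2'-diyl N-triflylphosphoramide C51H57F3NO5PS (10 mol%), 5 Å MS, toluene, −20 °C to rt, 9 added slowly
Reagents that add atoms: none
Why: The phosphoramide protonates the carbinol of 9, water leaves, and the (E)-ortho-quinone methide 11 (O=C8a–C4a=C4 of ring A, its cationic form stabilised by the para benzyloxy group of ring A and the three alkoxy groups of ring D) stays hydrogen-bonded and ion-paired to the chiral phosphoramide anion. It then serves as the heterodiene of an inverse-electron-demand hetero-Diels–Alder reaction with the electron-rich alkene 10, the closest known reaction type being the chiral Brønsted acid-catalysed [4+2] cycloaddition of ortho-quinone methides, generated in situ from ortho-hydroxybenzhydrols, with styrenes to give 2,4-diarylchromans. Ring C closes in this [4+2] mode, asynchronously with the C3–C4 bond leading; should it become stepwise, the O1–C2 bond forms by collapse of the ring A oxygen onto the para-benzyloxybenzyl cation, a 6-endo closure with respect to the former alkene. The 2,4-cis relation follows from endo approach of ring B to the (E)-methide, and the absolute configuration at C4, and with it at C2, from the catalyst anion shielding one face of the methide carbon, the racemic centre of 9 having been erased. Regiochemistry (CH2 to C4, O1 to the benzylic carbon) follows from the polarity of the two partners, and only ring A can furnish the heterodiene because all three oxygens of ring D are capped as benzyl ethers. The catalyst antipode that leads to (2R,4R) is to be fixed on small scale by correlation of the product, both antipodes being accessible from (R)- and (S)-1,1'-bi-2-naphthol.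

**Step 5**
Reactants: 12 1-{2,4,6-tris(benzyloxy)-3-[(2R,4R)-7-(benzyloxy)-2-[4-(benzyloxy)phenyl]-3,4-dihydro-2H-chromen-4-yl]phenyl}dodecan-1-one
Product: 13 1-{2,4,6-trihydroxy-3-[(2R,4R)-7-hydroxy-2-(4-hydroxyphenyl)-3,4-dihydro-2H-chromen-4-yl]phenyl}dodecan-1-one
Conditions: H2 (1 atm), 10% Pd/C, EtOAc/MeOH, rt
Reagents that add atoms: none
Why: Catalytic hydrogenolysis cleaves the five benzyl aryl ethers under neutral conditions, under which the ketone hydrogen-bonded between two ortho hydroxyls and the benzylic bonds at C2 and C4 of ring C are expected to persist, so that neither stereocentre is touched.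

**Compound list**

1 | 1,3,5-tris(benzyloxy)benzene | c1c(OCc2ccccc2)cc(OCc2ccccc2)cc1OCc1ccccc1 | starting material
2 | dodecanoic acid | CCCCCCCCCCCC(=O)O | starting material
3 | dodecanoic trifluoroacetic anhydride | CCCCCCCCCCCC(=O)OC(=O)C(F)(F)F | intermediate (not isolated)
4 | 1-[2,4,6-tris(benzyloxy)phenyl]dodecan-1-one | CCCCCCCCCCCC(=O)c1c(OCc2ccccc2)cc(OCc2ccccc2)cc1OCc1ccccc1 | intermediate
5 | N-{[2,4,6-tris(benzyloxy)-3-dodecanoylphenyl]methylidene}-N-methylmethanaminium dichlorophosphate | CCCCCCCCCCCC(=O)c1c(OCc2ccccc2)c(C=[N+](C)C)c(OCc2ccccc2)cc1OCc1ccccc1.[O-]P(=O)(Cl)Cl | intermediate (not isolated)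
6 | 2,4,6-tris(benzyloxy)-3-dodecanoylbenzaldehyde | CCCCCCCCCCCC(=O)c1c(OCc2ccccc2)c(C=O)c(OCc2ccccc2)cc1OCc1ccccc1 | intermediate
7 | 5-(benzyloxy)-2-bromophenol | Oc1cc(OCc2ccccc2)ccc1Br | starting material
8 | lithium 5-(benzyloxy)-2-lithiophenoxide | [Li]Oc1cc(OCc2ccccc2)ccc1[Li] | intermediate (not isolated)
9 | rac-1-[2,4,6-tris(benzyloxy)-3-{[4-(benzyloxy)-2-hydroxyphenyl](hydroxy)methyl}phenyl]dodecan-1-one (racemic carbinol) | CCCCCCCCCCCC(=O)c1c(OCc2ccccc2)c(C(O)c2ccc(OCc3ccccc3)cc2O)c(OCc2ccccc2)cc1OCc1ccccc1 | intermediate
10 | 4-(benzyloxy)styrene | C=Cc1ccc(OCc2ccccc2)cc1 | starting material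
11 | 1-{2,4,6-tris(benzyloxy)-3-[(E)-(4-(benzyloxy)-6-oxocyclohexa-2,4-dien-1-ylidene)methyl]phenyl}dodecan-1-one (ortho-quinone methide, ring D anti to the carbonyl) | CCCCCCCCCCCC(=O)c1c(OCc2ccccc2)c(/C=C2\C=CC(OCc3ccccc3)=CC2=O)c(OCc2ccccc2)cc1OCc1ccccc1 | intermediate (not isolated)
12 | 1-{2,4,6-tris(benzyloxy)-3-[(2R,4R)-7-(benzyloxy)-2-[4-(benzyloxy)phenyl]-3,4-dihydro-2H-chromen-4-yl]phenyl}dodecan-1-one (2,4-cis) | CCCCCCCCCCCC(=O)c1c(OCc2ccccc2)cc(OCc2ccccc2)c([C@@H]2C[C@H](c3ccc(OCc4ccccc4)cc3)Oc3cc(OCc4ccccc4)ccc32)c1OCc1ccccc1 | intermediate
13 | 1-{2,4,6-trihydroxy-3-[(2R,4R)-7-hydroxy-2-(4-hydroxyphenyl)-3,4-dihydro-2H-chromen-4-yl]phenyl}dodecan-1-one (2,4-cis) | CCCCCCCCCCCC(=O)c1c(O)cc(O)c([C@@H]2C[C@H](c3ccc(O)cc3)Oc3cc(O)ccc32)c1O | target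

**Step count and risks**

Total step count: 5. Longest linear sequence: 5 steps (1 → 4 → 6 → 9 → 12 → 13).

Steps most likely to fail:

1. Step 4. The catalyst anion may discriminate the two faces only weakly, because its ion pair with a methide carbon that carries the twisted, doubly ortho-substituted ring D may be loose. The cis preference may erode if the addition turns fully stepwise. The acid may start oligomerisation of 10, and a hydride may shift from an ortho benzyloxy CH2 to the benzylic cation. Fallback (resolution in place of catalyst control): setting out from 9, the same cycloaddition with 10 is run through 11 with an achiral acid, diphenyl phosphate (PhO)2P(O)OH (10 mol%) in CH2Cl2 at rt. This should give the 2,4-cis chroman as the racemate, that is 12 together with its (2S,4S) antipode ent-12 F1. Preparative HPLC on an amylose tris(3,5-dimethylphenylcarbamate) phase separates the two, and the route is rejoined at 12.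

2. Step 3. The aryllithium may attack or enolise the ketone, bromine–lithium exchange on the electron-rich phenoxide may stay incomplete, a benzylic OCH2 may be lithiated, and the very labile carbinol may ionise during chromatography (silica deactivated with Et3N is advised). Fallback (electrophilic substitution of a magnesium phenoxide in place of an aryllithium addition): setting out from 6, purchased 3-(benzyloxy)phenol is converted with EtMgBr in Et2O/toluene into bromomagnesium 3-(benzyloxy)phenoxide F2, which is stirred with 6 in toluene at rt. Ortho-selective hydroxyalkylation through a six-membered magnesium chelate, at the ortho carbon para to the benzyloxy group, should give 9 without any organolithium, and the route is rejoined there.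

3. Step 5. Over-reduction may occur (hydrogenolysis of the benzylic C2–O1 bond of ring C or reduction of the aryl ketone), or the reaction may stall before the hindered ethers of ring D are cleaved. Fallback (Lewis-acid benzyl transfer in place of hydrogenolysis): setting out from 12, BCl3 with pentamethylbenzene as benzyl-cation trap in CH2Cl2 at −78 °C, quenched with MeOH, should remove the five benzyl groups without a reductant and arrive directly at 13; no compound outside the list is made (F0).

**Further compounds**

F1 | step 4 | ent-12, 1-{2,4,6-tris(benzyloxy)-3-[(2S,4S)-7-(benzyloxy)-2-[4-(benzyloxy)phenyl]-3,4-dihydro-2H-chromen-4-yl]phenyl}dodecan-1-one | CCCCCCCCCCCC(=O)c1c(OCc2ccccc2)cc(OCc2ccccc2)c([C@H]2C[C@@H](c3ccc(OCc4ccccc4)cc3)Oc3cc(OCc4ccccc4)ccc32)c1OCc1ccccc1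
F2 | step 3 | bromomagnesium 3-(benzyloxy)phenoxide | Br[Mg]Oc1cccc(OCc2ccccc2)c1
F0 | step 5 | none | none
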